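## Retrosynthetic overview

1. Feature: ring A is a pentasubstituted benzene (C1 acyl, C2 OH, C3 CH3, C4 OH, C5 prenyl, C6 H). Oxygens at C2 and C4 flanking the C3 methyl, with a prenyl at C5, cannot be reached selectively by substituting a resorcinol, so ring A is built from open-chain pieces with its two oxygens differentiated from the start.
2. The C1–C(=O) bond comes from a photo-Fries shift of an (S)-lactoyl ester from O2 to C1. The only stereocentre, and ring B, are bought with (S)-3-(4-hydroxyphenyl)lactic acid.
3. Ring A, the only ring formed, closes by photochemical Wolff rearrangement of an acryloyl diazo ketone to a prenyl(vinyl)ketene and benzannulation with a 1-siloxypropyne (bonds C1–C2, C2–C3, C4–C5, C5–C6).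
4. The diazo enone comes from homoprenyl bromide and acrolein in three steps; the siloxyalkyne comes from propyne in one step.

Key step: step 5

Assumption: (S)-3-(4-hydroxyphenyl)lactic acid is taken as the commercial single enantiomer (otherwise one step from L-tyrosine by diazotisation with retention); ring A is numbered with the acyl-bearing carbon as C1.

## Route

Step 1
Reactants: 1 5-bromo-2-methylpent-2-ene; 2 acrolein
Product: 4 racemic 7-methylocta-1,6-dien-3-ol, via Grignard reagent 3 (not isolated)
Conditions: Mg, THF, rt to 40 °C; then 2, THF, −78 → 0 °C; aq. NH4Cl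
Reagents that add atoms: none
Why: Grignard formation and 1,2-addition to the aldehyde carbon of acrolein should give the vinyl carbinol; its stereocentre is racemic and is erased in step 2.

Step 2
Reactants: 4 racemic 7-methylocta-1,6-dien-3-ol
Product: 5 7-methylocta-1,6-dien-3-one
Conditions: IBX, DMSO, rt; product kept cold and used directly
Reagents that add atoms: none
Why: IBX oxidation of a secondary allylic alcohol is neutral and non-nucleophilic, so both alkenes and the polymerisation-prone vinyl ketone should survive.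

Step 3
Reactants: 5 7-methylocta-1,6-dien-3-one
Product: 7 4-diazo-7-methylocta-1,6-dien-3-one, via trifluoroacetyl diketone 6 (not isolated)
Conditions: LiN(SiMe3)2, THF, −78 °C (slow addition of 5); CF3CO2CH2CF3, −78 °C; 5% HCl; then MsN3, Et3N, H2O (1 equiv), MeCN, rt
Reagents that add atoms: methanesulfonyl azide, CS(=O)(=O)N=[N+]=[N-]
Why: Detrifluoroacetylative (Regitz-type deacylative) diazo transfer: kinetic deprotonation at C4, the only enolisable carbon, and Claisen acylation give a 1,3-diketone acidic enough to take the diazo group from mesyl azide with loss of the trifluoroacetyl group.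

Step 4
Reactants: 8 propyne
Product: 11 triisopropyl(prop-1-ynyloxy)silane, via propynyllithium 9 (not isolated), via lithium ynolate 10 (not isolated)
Conditions: LiN(SiMe3)2 (2.1 equiv), t-BuOOH (in decane), THF, −78 → 0 °C; then i-Pr3SiOTf, −78 → 0 °C
Reagents that add atoms: tert-butyl hydroperoxide, CC(C)(C)OO; triisopropylsilyl trifluoromethanesulfonate, CC(C)[Si](OS(=O)(=O)C(F)(F)F)(C(C)C)C(C)C
Why: Oxidation of a lithium acetylide by lithium tert-butyl peroxide gives the lithium ynolate, which the bulky silyl triflate should trap on oxygen and not on carbon (ynolate O-silylation).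

Step 5
Reactants: 7 4-diazo-7-methylocta-1,6-dien-3-one; 11 triisopropyl(prop-1-ynyloxy)silane
Product: 16 2-methyl-4-(3-methylbut-2-enyl)-3-(triisopropylsilyloxy)phenol, via vinylketene 12 (not isolated), via vinylcyclobutenone 13 (not isolated), via dienylketene 14 (not isolated), via cyclohexadienone 15 (not isolated)
Conditions: hν (254 nm, low-pressure mercury lamps, Vycor), degassed ClCH2CH2Cl, rt; then 80 °C
Reagents that add atoms: none
Why: Irradiation expels N2 from 7 and the vinyl group migrates from the carbonyl carbon to the diazo carbon (photochemical Wolff rearrangement, forming C5–C6) to give prenyl(vinyl)ketene 12, which the electron-rich siloxyalkyne 11 captures in a [2+2] cycloaddition (C2–C3 and C4–C5) to give 4-vinylcyclobutenone 13. Four-electron electrocyclic opening of 13 gives dienylketene 14, and ring A then closes by a six-electron electrocyclisation (C1–C2) to dienone 15, which tautomerises to phenol 16. This is the Danheiser benzannulation in its photochemical Wolff variant, a known route from α-diazo enones and siloxyalkynes to resorcinol monosilyl ethers. No stereocentre is formed. The selectivity needed is regiochemical: the nucleophilic methyl-bearing carbon of 11 attacks the ketene carbonyl carbon, so connectivity alone places CH3 (C3) between the two oxygens, the silyloxy carbon (C4) next to the prenyl carbon (C5) and the free hydroxyl (C2) next to unsubstituted C1. The geometry of the ring opening need not be controlled, because the isomer of 14 that cannot cyclise should revert to 13 at 80 °C.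

Step 6
Reactants: 17 (S)-3-(4-hydroxyphenyl)lactic acid
Product: 18 tert-butyldimethylsilyl (2S)-2-(tert-butyldimethylsilyloxy)-3-[4-(tert-butyldimethylsilyloxy)phenyl]propanoate
Conditions: TBSCl (3.5 equiv), imidazole, DMF, rt
Reagents that add atoms: tert-butyldimethylsilyl chloride, CC(C)(C)[Si](C)(C)Cl
Why: Exhaustive silylation of carboxyl, secondary hydroxyl and phenol with TBSCl/imidazole does not touch the stereocentre.

Step 7
Reactants: 18 tert-butyldimethylsilyl (2S)-2-(tert-butyldimethylsilyloxy)-3-[4-(tert-butyldimethylsilyloxy)phenyl]propanoate; 16 2-methyl-4-(3-methylbut-2-enyl)-3-(triisopropylsilyloxy)phenol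
Product: 20 2-methyl-4-(3-methylbut-2-enyl)-3-(triisopropylsilyloxy)phenyl (2S)-2-(tert-butyldimethylsilyloxy)-3-[4-(tert-butyldimethylsilyloxy)phenyl]propanoate, via acid chloride 19 (not isolated)
Conditions: (COCl)2, DMF (cat.), CH2Cl2, 0 °C → rt; concentrate; then 16, pyridine, DMAP (cat.), CH2Cl2, 0 °C → rt
Reagents that add atoms: none
Why: Oxalyl chloride/DMF converts the silyl ester into the acid chloride under neutral conditions that spare the silyl ethers, and pyridine/DMAP acyl transfer then esterifies the only free hydroxyl of 16 (the C2 oxygen), the weak base keeping the α-silyloxy centre from ketene-type racemisation.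

Step 8
Reactants: 20 aryl ester from step 7
Product: 21 (2S)-2-(tert-butyldimethylsilyloxy)-3-[4-(tert-butyldimethylsilyloxy)phenyl]-1-[2-hydroxy-3-methyl-5-(3-methylbut-2-enyl)-4-(triisopropylsilyloxy)phenyl]propan-1-one
Conditions: hν (254 nm, quartz), degassed cyclohexane (0.01 M), rt; recovered 16 recycled through step 7
Reagents that add atoms: none
Why: Photo-Fries rearrangement: homolysis of the ArO–C(=O) bond and in-cage recombination should occur at C1, the only open position (C3 carries CH3, the para carbon C5 carries prenyl), giving an ortho-hydroxy ketone that is photostable through its hydrogen bond; the stereocentre is not a radical site and should be retained.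

Step 9
Reactants: 21 ketone from step 8
Product: 22 Lespeflorin C5, (2S)-1-[2,4-dihydroxy-3-methyl-5-(3-methylbut-2-enyl)phenyl]-2-hydroxy-3-(4-hydroxyphenyl)propan-1-one
Conditions: Bu4NF/AcOH (1:1, 4 equiv), THF, 0 °C → rt
Reagents that add atoms: none
Why: Fluoride-mediated cleavage of the two aryl silyl ethers and the α-keto silyl ether, buffered with acetic acid so that the α-hydroxy ketone should neither epimerise nor undergo ketol shift and the prenyl group sees no strong acid.

## Compound list

1 | 5-bromo-2-methylpent-2-ene | CC(C)=CCCBr | starting material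
2 | acrolein | C=CC=O | starting material
3 | (4-methylpent-3-enyl)magnesium bromide | CC(C)=CCC[Mg]Br | intermediate
4 | 7-methylocta-1,6-dien-3-ol (racemic) | C=CC(O)CCC=C(C)C | intermediate
5 | 7-methylocta-1,6-dien-3-one | C=CC(=O)CCC=C(C)C | intermediate
6 | 1,1,1-trifluoro-3-(3-methylbut-2-enyl)hex-5-ene-2,4-dione (racemic, enolised) | C=CC(=O)C(CC=C(C)C)C(=O)C(F)(F)F | intermediate
7 | 4-diazo-7-methylocta-1,6-dien-3-one | C=CC(=O)C(=[N+]=[N-])CC=C(C)C | intermediate
8 | propyne | CC#C | starting material
9 | prop-1-ynyllithium | CC#C[Li] | intermediate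
10 | lithium prop-1-yn-1-olate | CC#C[O-].[Li+] | intermediate
11 | triisopropyl(prop-1-ynyloxy)silane | CC#CO[Si](C(C)C)(C(C)C)C(C)C | intermediate
12 | 2-ethenyl-5-methylhexa-1,4-dien-1-one (prenyl(vinyl)ketene) | C=CC(CC=C(C)C)=C=O | intermediate
13 | 4-ethenyl-2-methyl-4-(3-methylbut-2-enyl)-3-(triisopropylsilyloxy)cyclobut-2-en-1-one (racemic) | CC1=C(O[Si](C(C)C)(C(C)C)C(C)C)C(C=C)(CC=C(C)C)C1=O | intermediate
14 | (3E)-2-methyl-4-(3-methylbut-2-enyl)-3-(triisopropylsilyloxy)hexa-1,3,5-trien-1-one | O=C=C(C)/C(O[Si](C(C)C)(C(C)C)C(C)C)=C(/CC=C(C)C)C=C | intermediate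
15 | 2-methyl-4-(3-methylbut-2-enyl)-3-(triisopropylsilyloxy)cyclohexa-2,4-dien-1-one | CC1=C(O[Si](C(C)C)(C(C)C)C(C)C)C(CC=C(C)C)=CCC1=O | intermediate
16 | 2-methyl-4-(3-methylbut-2-enyl)-3-(triisopropylsilyloxy)phenol | CC(C)=CCc1ccc(O)c(C)c1O[Si](C(C)C)(C(C)C)C(C)C | intermediate
17 | (S)-3-(4-hydroxyphenyl)lactic acid | O=C(O)[C@@H](O)Cc1ccc(O)cc1 | starting material
18 | tert-butyldimethylsilyl (2S)-2-(tert-butyldimethylsilyloxy)-3-[4-(tert-butyldimethylsilyloxy)phenyl]propanoate | CC(C)(C)[Si](C)(C)OC(=O)[C@@H](O[Si](C)(C)C(C)(C)C)Cc1ccc(O[Si](C)(C)C(C)(C)C)cc1 | intermediate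
19 | (2S)-2-(tert-butyldimethylsilyloxy)-3-[4-(tert-butyldimethylsilyloxy)phenyl]propanoyl chloride | O=C(Cl)[C@@H](O[Si](C)(C)C(C)(C)C)Cc1ccc(O[Si](C)(C)C(C)(C)C)cc1 | intermediate
20 | 2-methyl-4-(3-methylbut-2-enyl)-3-(triisopropylsilyloxy)phenyl (2S)-2-(tert-butyldimethylsilyloxy)-3-[4-(tert-butyldimethylsilyloxy)phenyl]propanoate | CC(C)=CCc1ccc(OC(=O)[C@@H](O[Si](C)(C)C(C)(C)C)Cc2ccc(O[Si](C)(C)C(C)(C)C)cc2)c(C)c1O[Si](C(C)C)(C(C)C)C(C)C | intermediate
21 | (2S)-2-(tert-butyldimethylsilyloxy)-3-[4-(tert-butyldimethylsilyloxy)phenyl]-1-[2-hydroxy-3-methyl-5-(3-methylbut-2-enyl)-4-(triisopropylsilyloxy)phenyl]propan-1-one | CC(C)=CCc1cc(C(=O)[C@@H](O[Si](C)(C)C(C)(C)C)Cc2ccc(O[Si](C)(C)C(C)(C)C)cc2)c(O)c(C)c1O[Si](C(C)C)(C(C)C)C(C)C | intermediate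
22 | Lespeflorin C5, (2S)-1-[2,4-dihydroxy-3-methyl-5-(3-methylbut-2-enyl)phenyl]-2-hydroxy-3-(4-hydroxyphenyl)propan-1-one | CC(C)=CCc1cc(C(=O)[C@@H](O)Cc2ccc(O)cc2)c(O)c(C)c1O | target

## Step count and risks

Total steps: 9. Longest linear sequence: 7 (steps 1, 2, 3, 5, 7, 8, 9); steps 4 and 6 are side branches.

**Step 5 (benzannulation).** Three processes may erode it. The photogenerated carbene may undergo a 1,2-hydrogen shift from the allylic CH2 instead of vinyl migration. The diazo group may add across the acryloyl alkene of a second molecule. The ketene may dimerise or acylate the product phenol.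
Fallback: ring A is taken from a preformed resorcinol and the prenyl group is installed by Claisen rearrangement and cross-metathesis. This draws on no compound of the route; it sets out from commercial 2-methylbenzene-1,3-diol and comes back at phenol 16. Mono-allylation (allyl bromide, K2CO3, acetone) should give 2-methyl-3-(prop-2-enyloxy)phenol F1. Pivaloylation of the remaining hydroxyl (t-BuCOCl, Et3N, DMAP) should give 2-methyl-3-(prop-2-enyloxy)phenyl 2,2-dimethylpropanoate F2. Aromatic Claisen rearrangement (N,N-diethylaniline, 190 °C) should move the allyl group to the only free ortho carbon and give 3-hydroxy-2-methyl-4-(prop-2-enyl)phenyl 2,2-dimethylpropanoate F3. Silylation of the liberated hindered hydroxyl (i-Pr3SiOTf, 2,6-lutidine) should give 2-methyl-4-(prop-2-enyl)-3-(triisopropylsilyloxy)phenyl 2,2-dimethylpropanoate F4. Cross-metathesis with 2-methylbut-2-ene (second-generation Grubbs catalyst, (H2IMes)(PCy3)Cl2Ru=CHPh) should convert allyl into prenyl and give 2-methyl-4-(3-methylbut-2-enyl)-3-(triisopropylsilyloxy)phenyl 2,2-dimethylpropanoate F5. Reductive removal of the pivalate (i-Bu2AlH, CH2Cl2, −78 °C) should return 16.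

**Step 8 (photo-Fries).** The radical pair may escape the solvent cage and return phenol 16, the acyl radical may lose CO, and conversion may stall as the product absorbs the light.
Fallback: the C1–acyl bond is made by directed ortho-lithiation and a Weinreb ketone synthesis. It sets out from phenol 16 and acid chloride 19 and comes back at ketone 21. Protection of 16 (MOMCl, i-Pr2NEt) should give [3-(methoxymethoxy)-2-methyl-6-(3-methylbut-2-enyl)phenoxy]triisopropylsilane F6. Acid chloride 19 with MeNHOMe·HCl and pyridine should give (2S)-2-(tert-butyldimethylsilyloxy)-3-[4-(tert-butyldimethylsilyloxy)phenyl]-N-methoxy-N-methylpropanamide F7. Lithiation of F6 at the carbon ortho to the MOM ether (n-BuLi, TMEDA, THF, 0 °C) should give [2-(methoxymethoxy)-3-methyl-5-(3-methylbut-2-enyl)-4-(triisopropylsilyloxy)phenyl]lithium F8. Its addition to F7 at −78 °C should give (2S)-2-(tert-butyldimethylsilyloxy)-3-[4-(tert-butyldimethylsilyloxy)phenyl]-1-[2-(methoxymethoxy)-3-methyl-5-(3-methylbut-2-enyl)-4-(triisopropylsilyloxy)phenyl]propan-1-one F9 through the chelated tetrahedral intermediate, without epimerisation. Selective cleavage of the MOM ether ortho to the carbonyl (ZnBr2, n-PrSH, CH2Cl2, 0 °C) should give 21.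

**Step 3 (diazo transfer).** The cross-conjugated enolate of an unsubstituted vinyl ketone may add to unreacted enone in Michael fashion and oligomerise, and the acryloyl diazo ketone may be lost by bimolecular dipolar cycloaddition on concentration (it should be kept cold, dilute and used at once).
Fallback: the same vinylketene is generated thermally by dehydrochlorination, with no diazo compound. It sets out from siloxyalkyne 11 (with commercial ethyl (E)-but-2-enoate and 1-bromo-3-methylbut-2-ene) and comes back at vinylketene 12, and so at phenol 16. Deconjugative α-alkylation of the crotonate dienolate (LiN(i-Pr)2, HMPA, THF, −78 °C; prenyl bromide) should give racemic ethyl 2-ethenyl-5-methylhex-4-enoate F10. Saponification (LiOH, THF/H2O) should give 2-ethenyl-5-methylhex-4-enoic acid F11. Oxalyl chloride with catalytic DMF should give 2-ethenyl-5-methylhex-4-enoyl chloride F12. Slow addition of F12 to Et3N and 11 in toluene at rt, then 80 °C, should generate 12, which enters the same cycloaddition and electrocyclic cascade to 16.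

## Further compounds

F1 | step 5 | 2-methyl-3-(prop-2-enyloxy)phenol | C=CCOc1cccc(O)c1C
F2 | step 5 | 2-methyl-3-(prop-2-enyloxy)phenyl 2,2-dimethylpropanoate | C=CCOc1cccc(OC(=O)C(C)(C)C)c1C
F3 | step 5 | 3-hydroxy-2-methyl-4-(prop-2-enyl)phenyl 2,2-dimethylpropanoate | C=CCc1ccc(OC(=O)C(C)(C)C)c(C)c1O
F4 | step 5 | 2-methyl-4-(prop-2-enyl)-3-(triisopropylsilyloxy)phenyl 2,2-dimethylpropanoate | C=CCc1ccc(OC(=O)C(C)(C)C)c(C)c1O[Si](C(C)C)(C(C)C)C(C)C
F5 | step 5 | 2-methyl-4-(3-methylbut-2-enyl)-3-(triisopropylsilyloxy)phenyl 2,2-dimethylpropanoate | CC(C)=CCc1ccc(OC(=O)C(C)(C)C)c(C)c1O[Si](C(C)C)(C(C)C)C(C)C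
F6 | step 8 | [3-(methoxymethoxy)-2-methyl-6-(3-methylbut-2-enyl)phenoxy]triisopropylsilane | COCOc1ccc(CC=C(C)C)c(O[Si](C(C)C)(C(C)C)C(C)C)c1C
F7 | step 8 | (2S)-2-(tert-butyldimethylsilyloxy)-3-[4-(tert-butyldimethylsilyloxy)phenyl]-N-methoxy-N-methylpropanamide | CON(C)C(=O)[C@@H](O[Si](C)(C)C(C)(C)C)Cc1ccc(O[Si](C)(C)C(C)(C)C)cc1
F8 | step 8 | [2-(methoxymethoxy)-3-methyl-5-(3-methylbut-2-enyl)-4-(triisopropylsilyloxy)phenyl]lithium | [Li]c1cc(CC=C(C)C)c(O[Si](C(C)C)(C(C)C)C(C)C)c(C)c1OCOC
F9 | step 8 | (2S)-2-(tert-butyldimethylsilyloxy)-3-[4-(tert-butyldimethylsilyloxy)phenyl]-1-[2-(methoxymethoxy)-3-methyl-5-(3-methylbut-2-enyl)-4-(triisopropylsilyloxy)phenyl]propan-1-one | CC(C)=CCc1cc(C(=O)[C@@H](O[Si](C)(C)C(C)(C)C)Cc2ccc(O[Si](C)(C)C(C)(C)C)cc2)c(OCOC)c(C)c1O[Si](C(C)C)(C(C)C)C(C)C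
F10 | step 3 | ethyl 2-ethenyl-5-methylhex-4-enoate (racemic) | CCOC(=O)C(C=C)CC=C(C)C
F11 | step 3 | 2-ethenyl-5-methylhex-4-enoic acid (racemic) | OC(=O)C(C=C)CC=C(C)C
F12 | step 3 | 2-ethenyl-5-methylhex-4-enoyl chloride (racemic) | ClC(=O)C(C=C)CC=C(C)C
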